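**Plan**
- Numbering: C1 is the ring carbon bearing C7H2OBz, C2–C4 are the diene CH carbons, C5 is CH–OBz and C6 is CH–OH.
- Retrosynthesis: O6 is silylated, the O7–benzoyl bond is cut and C7 is raised to the aldehyde; then C5–C6 and C1–C2 are cut, leaving (E)-4-(benzoyloxy)but-2-enal and (E)-3-(triisopropylsilyloxy)acrolein.
- Enabling feature: with C7 as CHO, ring C1–C6 is a cyclohexa-1,3-diene-1-carbaldehyde (C7=O conjugated with C1=C2–C3=C4). Its two sp3 carbons carry one oxygen each, so C2–C5 with O5 can come from one enal and C7, C1, C6 with O6 from the other.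
- Forward: the two enals are made separately (one step; two steps), the six-membered ring closes in a single amine-catalysed condensation, and reduction, benzoylation and desilylation finish the target.
- Stereochemistry: both centres arise in the ring-forming step. C5 is set by face shielding of the dienamine by the (S)-prolinol ether, and C6 is set trans to it by the endo approach of the E-configured acceptor; no later step breaks a bond at C5 or C6.

Key step: step 4

Assumption: the absolute sense of step 4 is assigned from the steric-shielding model of diarylprolinol silyl ethers; if the opposite sense were found, the (R)-configured amine would be used with nothing else changed.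

Step 1
Reactants: 1 allyl benzoate (prop-2-en-1-yl benzoate); 2 (E)-crotonaldehyde ((E)-but-2-enal)
Product: 3 (E)-4-oxobut-2-en-1-yl benzoate
Conditions: 2 (5 equiv), second-generation Hoveyda–Grubbs catalyst RuCl2(H2IMes)(=CH-2-iPrO-C6H4) (2.5 mol %), CH2Cl2, 40 °C
Reagents that add atoms: (E)-crotonaldehyde (2), C/C=C/C=O
Why: Olefin cross-metathesis of a terminal allylic ester with an excess of an enal is well precedented and, being reversible, should deliver the thermodynamically favoured E enal while propene escapes; no stereocentre is formed.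

Step 2
Reactants: 4 1,1,3,3-tetramethoxypropane
Product: 6 sodium (E)-3-oxoprop-1-en-1-olate, via malonaldehyde 5 (not isolated)
Conditions: sulfonic acid ion-exchange resin (H+ form, cat.), H2O, rt; filter; NaOH (1.0 equiv), 0 °C; freeze-dry, dry in vacuo
Reagents that add atoms: water, O; sodium hydroxide, [Na+].[OH-]
Why: Acid-catalysed acetal hydrolysis frees malonaldehyde, whose acidic enol is neutralised with one equivalent of base to the stable, E-configured sodium enolate; no stereocentre is formed.

Step 3
Reactants: 6 sodium (E)-3-oxoprop-1-en-1-olate; 7 triisopropylsilyl chloride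
Product: 8 (E)-3-(triisopropylsilyloxy)acrolein ((E)-3-[(triisopropylsilyl)oxy]prop-2-enal)
Conditions: 7 (1.05 equiv), DMF, 0 °C → rt
Reagents that add atoms: triisopropylsilyl chloride (7), CC(C)[Si](Cl)(C(C)C)C(C)C
Why: O-Silylation of a vinylogous carboxylate: the hard silicon electrophile should attack the enolate oxygen with retention of the extended E geometry, as in the known preparation of the tert-butyldimethylsilyl analogue; no stereocentre is formed.

Step 4
Reactants: 3 (E)-4-oxobut-2-en-1-yl benzoate; 8 (E)-3-(triisopropylsilyloxy)acrolein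
Product: 11 (5R,6R)-5-(benzoyloxy)-6-(triisopropylsilyloxy)cyclohexa-1,3-diene-1-carbaldehyde, via dienamine 9 (not isolated), via aminocyclohexene carbaldehyde 10 (not isolated)
Conditions: (S)-2-[diphenyl(trimethylsilyloxy)methyl]pyrrolidine (20 mol %), PhCO2H (20 mol %), 8 (2.5 equiv), 3 added over 8 h, toluene, −20 °C
Reagents that add atoms: (E)-3-(triisopropylsilyloxy)acrolein (8), O=C/C=C/O[Si](C(C)C)(C(C)C)C(C)C
Why: Proposed new method: the secondary amine should convert 3 into the (1E,3E)-dienamine 9 and 8 into its iminium ion, after which the dienamine terminus C5 adds to the silyloxy-bearing carbon C6 and the enamine carbon C1 so formed closes on the conjugated iminium carbon C2 (an endo-selective formal [4+2] cycloaddition, the six-membered ring closing either in concert or by a 6-(enolexo)-exo-trig Mannich reaction) to give 10, which loses the amine by E1cB elimination to create C1=C2 and release the catalyst. The closest known reaction type is the proline- or prolinol-ether-catalysed [4+2] condensation of two enals to cyclohexa-1,3-diene-1-carbaldehydes, known also with γ-acyloxy enals as the dienamine partner, whereas a β-silyloxy enal as the acceptor is what has not been shown. C5 is controlled by the catalyst: its CPh2OTMS group blocks one face of the s-cis dienamine, so C6 should be delivered to the Si face of C5, which with the (S)-amine corresponds to 5R. C6 is controlled relative to C5 by the endo arrangement of the E-configured acceptor (iminium carbon under the diene, silyloxy group pointing away), which places the two oxygens trans and gives 6R, and the same amine on the iminium ion exposes the matching Si face of C6. The step needs cross- over self-condensation and survival of the C6–O bond: only 3 has γ-hydrogens and can form a dienamine, 8 is kept in excess while 3 is added slowly, and the bulky silyl group, the apolar solvent and the low temperature are chosen to hold back amine addition–elimination at C6, loss of silanol and aromatisation.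

Step 5
Reactants: 11 (5R,6R)-5-(benzoyloxy)-6-(triisopropylsilyloxy)cyclohexa-1,3-diene-1-carbaldehyde
Product: 12 (1R,6R)-5-(hydroxymethyl)-6-(triisopropylsilyloxy)cyclohexa-2,4-dien-1-yl benzoate
Conditions: NaBH4 (1.0 equiv), CeCl3·7H2O (1.0 equiv), MeOH, −78 °C; aq. NH4Cl
Reagents that add atoms: none
Why: Luche reduction: the cerium salt in methanol should direct borohydride to 1,2-addition at the dienal carbonyl at low temperature, leaving the diene, the benzoate and the silyl ether, and hence C5 and C6, untouched.

Step 6
Reactants: 12 (1R,6R)-5-(hydroxymethyl)-6-(triisopropylsilyloxy)cyclohexa-2,4-dien-1-yl benzoate; 13 benzoyl chloride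
Product: 14 [(5R,6R)-5-(benzoyloxy)-6-(triisopropylsilyloxy)cyclohexa-1,3-dien-1-yl]methyl benzoate
Conditions: 13 (1.2 equiv), pyridine, DMAP (5 mol %), CH2Cl2, 0 °C
Reagents that add atoms: benzoyl chloride (13), O=C(Cl)c1ccccc1
Why: DMAP-catalysed esterification of the only free hydroxyl, a primary allylic one; O6 is blocked by silicon, so no regiochemical question arises and no stereocentre is involved.

Step 7
Reactants: 14 [(5R,6R)-5-(benzoyloxy)-6-(triisopropylsilyloxy)cyclohexa-1,3-dien-1-yl]methyl benzoate
Product: 15 [(5R,6R)-5-(benzoyloxy)-6-hydroxycyclohexa-1,3-dien-1-yl]methyl benzoate (CNP0113836.1)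
Conditions: HF·pyridine, pyridine, THF, 0 °C → rt
Reagents that add atoms: none
Why: Fluoride-mediated desilylation under buffered, weakly acidic conditions breaks only the Si–O bond, so C6 keeps its configuration, and it avoids the free alkoxide that would trigger benzoyl migration from O5 or O7 or elimination towards the arene.

**Compound list**
1 | allyl benzoate (prop-2-en-1-yl benzoate) | C=CCOC(=O)c1ccccc1 | starting material
2 | (E)-but-2-enal (crotonaldehyde) | C/C=C/C=O | starting material
3 | (E)-4-oxobut-2-en-1-yl benzoate | O=C/C=C/COC(=O)c1ccccc1 | intermediate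
4 | 1,1,3,3-tetramethoxypropane | COC(OC)CC(OC)OC | starting material
5 | propanedial (malonaldehyde) | O=CCC=O | intermediate
6 | sodium (E)-3-oxoprop-1-en-1-olate | [Na+].[O-]/C=C/C=O | intermediate
7 | triisopropylsilyl chloride | CC(C)[Si](Cl)(C(C)C)C(C)C | starting material
8 | (E)-3-(triisopropylsilyloxy)acrolein | O=C/C=C/O[Si](C(C)C)(C(C)C)C(C)C | intermediate
9 | (1E,3E)-4-{(2S)-2-[diphenyl(trimethylsilyloxy)methyl]pyrrolidin-1-yl}buta-1,3-dien-1-yl benzoate | O=C(O/C=C/C=C/N1CCC[C@H]1C(c1ccccc1)(c1ccccc1)O[Si](C)(C)C)c1ccccc1 | intermediate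
10 | (1S,2S,5R,6R)-5-(benzoyloxy)-2-{(2S)-2-[diphenyl(trimethylsilyloxy)methyl]pyrrolidin-1-yl}-6-(triisopropylsilyloxy)cyclohex-3-ene-1-carbaldehyde (drawn as the free aldehyde) | O=C[C@H]1[C@@H](N2CCC[C@H]2C(c2ccccc2)(c2ccccc2)O[Si](C)(C)C)C=C[C@@H](OC(=O)c2ccccc2)[C@@H]1O[Si](C(C)C)(C(C)C)C(C)C | intermediate
11 | (5R,6R)-5-(benzoyloxy)-6-(triisopropylsilyloxy)cyclohexa-1,3-diene-1-carbaldehyde | O=CC1=CC=C[C@@H](OC(=O)c2ccccc2)[C@@H]1O[Si](C(C)C)(C(C)C)C(C)C | intermediate
12 | (1R,6R)-5-(hydroxymethyl)-6-(triisopropylsilyloxy)cyclohexa-2,4-dien-1-yl benzoate | OCC1=CC=C[C@@H](OC(=O)c2ccccc2)[C@@H]1O[Si](C(C)C)(C(C)C)C(C)C | intermediate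
13 | benzoyl chloride | O=C(Cl)c1ccccc1 | starting material
14 | [(5R,6R)-5-(benzoyloxy)-6-(triisopropylsilyloxy)cyclohexa-1,3-dien-1-yl]methyl benzoate | O=C(OCC1=CC=C[C@@H](OC(=O)c2ccccc2)[C@@H]1O[Si](C(C)C)(C(C)C)C(C)C)c1ccccc1 | intermediate
15 | [(5R,6R)-5-(benzoyloxy)-6-hydroxycyclohexa-1,3-dien-1-yl]methyl benzoate | O=C(OCC1=CC=C[C@@H](OC(=O)c2ccccc2)[C@@H]1O)c1ccccc1 | target

**Step count and risks**
Total steps: 7. Longest linear sequence: 6 steps (steps 2, 3, 4, 5, 6, 7, from 4 to 15).

Steps most likely to fail:

1. Step 4. The amine may be consumed by addition–elimination at C6 of 8, 3 may condense with itself faster than with 8, the oxygens may end up cis through an exo approach, or silanol may be lost with aromatisation. The fallback uses known chemistry only: the ring is taken from the arene chiral pool and the trans relationship is made by inversion.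
   - It leaves the main line before the two enals are needed. It sets out from the silyl chloride 7 (the only numbered compound it uses) together with commercial (1S,2S)-3-bromocyclohexa-3,5-diene-1,2-diol F1, the dioxygenase cis-dihydrodiol of bromobenzene, and it comes back at alcohol 12.
   - Diimide (from KO2CN=NCO2K and AcOH, MeOH, 0 °C) should saturate the unsubstituted double bond and give (1S,2S)-3-bromocyclohex-3-ene-1,2-diol F2.
   - Mitsunobu esterification with benzoic acid (PPh3, DIAD, THF, 0 °C) at the less hindered hydroxyl remote from bromine should invert that centre and give (1R,2S)-3-bromo-2-hydroxycyclohex-3-en-1-yl benzoate F3.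
   - Silylation of the remaining hydroxyl with 7 (imidazole, DMAP, DMF, 40 °C) should give (1R,2S)-3-bromo-2-(triisopropylsilyloxy)cyclohex-3-en-1-yl benzoate F4.
   - Allylic bromination (NBS, AIBN, PhCF3, 80 °C) should give (1R,2S)-3,5-dibromo-2-(triisopropylsilyloxy)cyclohex-3-en-1-yl benzoate F5 as both epimers at the new C–Br carbon.
   - DBU (THF, rt) should remove HBr to give (1R,6S)-5-bromo-6-(triisopropylsilyloxy)cyclohexa-2,4-dien-1-yl benzoate F6.
   - Stille coupling with (tributylstannyl)methanol (Pd(PPh3)4, dioxane, 80 °C) should replace bromine by CH2OH and give 12, from which steps 6 and 7 follow unchanged.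

2. Step 7. Cleavage of the hindered secondary triisopropylsilyl ether may be slow, and forcing it may bring benzoyl migration onto O6 or loss of benzoic acid with aromatisation. The fallback carries a more labile silyl group from the start; it sets out from enolate 6 and comes back at target 15.
   - Silylation of 6 with tert-butyldimethylsilyl chloride (DMF, 0 °C) should give (E)-3-(tert-butyldimethylsilyloxy)acrolein F7.
   - Condensation with 3 as in step 4 should give (5R,6R)-5-(benzoyloxy)-6-(tert-butyldimethylsilyloxy)cyclohexa-1,3-diene-1-carbaldehyde F8.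
   - Reduction and benzoylation as in steps 5 and 6 should give (1R,6R)-6-(tert-butyldimethylsilyloxy)-5-(hydroxymethyl)cyclohexa-2,4-dien-1-yl benzoate F9 and then [(5R,6R)-5-(benzoyloxy)-6-(tert-butyldimethylsilyloxy)cyclohexa-1,3-dien-1-yl]methyl benzoate F10.
   - The silyl ether of F10 should then be cleaved by HF·pyridine in THF at 0 °C within a short time to give 15.

3. Step 5. The borohydride/methanol medium may cause base-induced loss of benzoic acid or silanol from the dienal with aromatisation, or methanolysis of the C5 benzoate. The fallback is global hydride reduction followed by double acylation; it sets out from 11 and comes back at 14.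
   - Diisobutylaluminium hydride, i-Bu2AlH (3.5 equiv, CH2Cl2, −78 °C), should reduce the aldehyde and cleave the C5 benzoate to give (1R,6R)-5-(hydroxymethyl)-6-(triisopropylsilyloxy)cyclohexa-2,4-dien-1-ol F11.
   - Both hydroxyls are then benzoylated with 13 (2.5 equiv, pyridine, DMAP, CH2Cl2, 0 °C) to give 14, so that step 6 is absorbed.

Further compounds
F1 | step 4 | (1S,2S)-3-bromocyclohexa-3,5-diene-1,2-diol | BrC1=CC=C[C@H](O)[C@@H]1O
F2 | step 4 | (1S,2S)-3-bromocyclohex-3-ene-1,2-diol | BrC1=CCC[C@H](O)[C@@H]1O
F3 | step 4 | (1R,2S)-3-bromo-2-hydroxycyclohex-3-en-1-yl benzoate | BrC1=CCC[C@@H](OC(=O)c2ccccc2)[C@@H]1O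
F4 | step 4 | (1R,2S)-3-bromo-2-(triisopropylsilyloxy)cyclohex-3-en-1-yl benzoate | BrC1=CCC[C@@H](OC(=O)c2ccccc2)[C@@H]1O[Si](C(C)C)(C(C)C)C(C)C
F5 | step 4 | (1R,2S)-3,5-dibromo-2-(triisopropylsilyloxy)cyclohex-3-en-1-yl benzoate (both C5 epimers) | BrC1=CC(Br)C[C@@H](OC(=O)c2ccccc2)[C@@H]1O[Si](C(C)C)(C(C)C)C(C)C
F6 | step 4 | (1R,6S)-5-bromo-6-(triisopropylsilyloxy)cyclohexa-2,4-dien-1-yl benzoate | BrC1=CC=C[C@@H](OC(=O)c2ccccc2)[C@@H]1O[Si](C(C)C)(C(C)C)C(C)C
F7 | step 7 | (E)-3-(tert-butyldimethylsilyloxy)acrolein | O=C/C=C/O[Si](C)(C)C(C)(C)C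
F8 | step 7 | (5R,6R)-5-(benzoyloxy)-6-(tert-butyldimethylsilyloxy)cyclohexa-1,3-diene-1-carbaldehyde | O=CC1=CC=C[C@@H](OC(=O)c2ccccc2)[C@@H]1O[Si](C)(C)C(C)(C)C
F9 | step 7 | (1R,6R)-6-(tert-butyldimethylsilyloxy)-5-(hydroxymethyl)cyclohexa-2,4-dien-1-yl benzoate | OCC1=CC=C[C@@H](OC(=O)c2ccccc2)[C@@H]1O[Si](C)(C)C(C)(C)C
F10 | step 7 | [(5R,6R)-5-(benzoyloxy)-6-(tert-butyldimethylsilyloxy)cyclohexa-1,3-dien-1-yl]methyl benzoate | O=C(OCC1=CC=C[C@@H](OC(=O)c2ccccc2)[C@@H]1O[Si](C)(C)C(C)(C)C)c1ccccc1
F11 | step 5 | (1R,6R)-5-(hydroxymethyl)-6-(triisopropylsilyloxy)cyclohexa-2,4-dien-1-ol | OCC1=CC=C[C@@H](O)[C@@H]1O[Si](C(C)C)(C(C)C)C(C)C
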